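**Retrosynthetic overview**
1. Ring B (ten-membered) is closed last, at C6–C7. A butenolide, as its silyloxyfuran, attacks a C6 aldehyde in an intramolecular vinylogous Mukaiyama aldol, and E1cB loss of the C6 silyloxy group gives the (6E) enol-lactone alkene.
2. Ring C (butenolide) comes from an intramolecular Horner–Wadsworth–Emmons reaction on a C8 ketone. The C9–C10 bond comes from a suprafacial ketal Claisen rearrangement of a C12β allylic alcohol.
3. That alcohol comes from the carvone enone by Weitz–Scheffer epoxidation and a radical 1,3-transposition. The C14 acetate is the degraded isopropenyl group (ozonolysis, Baeyer–Villiger).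
4. Key union: the C1–C2 bond, by aldol addition of the (S)-carvone lithium enolate (ring A) to a C2–C6 aldehyde. Oxidation, C1 methylation anti to the isopropenyl group and CBS reduction then fix C1 and C2.
5. The aldehyde (C5 stereocentre) comes from methallyl alcohol by Sharpless epoxidation and allyl Grignard opening. Ring order: A (bought in), then C, then B.

Assumption: locants follow briarane numbering (C1 quaternary, C2 isovalerate carbinol, C5 tertiary carbinol, C6=C7, C8/C17/C19 butenolide, C10 ring-fusion CH, C11=C12, C14 acetate carbinol). α is the ring A face that carries the C14 substituent and β is the face that carries the C1 methyl.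

**Step 1**
Reactants: 1 methallyl alcohol
Product: 2 (R)-2-methylglycidol
Conditions: Ti(OiPr)4 (5 mol %), diisopropyl D-(−)-tartrate (6 mol %), cumene hydroperoxide, 4 Å MS, CH2Cl2, −20 °C
Reagents that add atoms: cumene hydroperoxide CC(C)(OO)c1ccccc1
Why: Sharpless asymmetric epoxidation, in which the D-(−)-tartrate titanium complex delivers oxygen to one face of the allylic alcohol and sets the future C5 as the (R)-epoxide in about 94% ee, the minor antipode being removed later as a diastereomer.

**Step 2**
Reactants: 2 (R)-2-methylglycidol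
Product: 3 (S)-2-methylhex-5-ene-1,2-diol
Conditions: allylMgCl (2.5 equiv), CuI (10 mol %), THF, −30 → 0 °C; aq NH4Cl
Reagents that add atoms: allylmagnesium chloride C=CC[Mg]Cl
Why: Copper-catalysed SN2 opening of the 2,2-disubstituted epoxide at its free CH2 terminus leaves the C–O bond at the quaternary carbon untouched, so C5 keeps its shape (the descriptor becomes S only through CIP ranking) and the degenerate Payne shift of the alkoxide cannot racemise it.

**Step 3**
Reactants: 3 (S)-2-methylhex-5-ene-1,2-diol
Product: 4 (4S)-4-(but-3-enyl)-2,2,4-trimethyl-1,3-dioxolane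
Conditions: Me2C(OMe)2, PPTS (cat.), CH2Cl2, rt
Reagents that add atoms: 2,2-dimethoxypropane COC(C)(C)OC
Why: Acid-catalysed transketalisation ties the C5 and C6 oxygens into one acetonide that survives every base, hydride, oxidant and radical step up to step 19, and no stereocentre is touched.

**Step 4**
Reactants: 4 (4S)-4-(but-3-enyl)-2,2,4-trimethyl-1,3-dioxolane
Product: 6 3-[(4S)-2,2,4-trimethyl-1,3-dioxolan-4-yl]propanal, via secondary ozonide 5 (not isolated)
Conditions: O3, CH2Cl2, −78 °C; Me2S, −78 °C → rt
Reagents that add atoms: ozone [O-][O+]=O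
Why: Ozonolysis (Criegee mechanism) with reductive work-up cleaves the only alkene to the C2 aldehyde and leaves the acetonide and C5 alone.

**Step 5**
Reactants: 7 (S)-(+)-carvone; 6 3-[(4S)-2,2,4-trimethyl-1,3-dioxolan-4-yl]propanal
Product: 9 C1–C2 aldol adduct (side chain trans to isopropenyl; C2 carbinol epimers), via lithium dienolate 8 (not isolated)
Conditions: LiN(iPr)2 (1.05 equiv), THF, −78 °C; 6, −78 °C; AcOH, −78 °C
Reagents that add atoms: none
Why: Kinetic deprotonation of carvone at its only saturated α-CH2 gives the cross-conjugated lithium dienolate, which adds to the aldehyde in a Zimmerman–Traxler aldol addition faster than proton transfer and forges the hindered C1–C2 bond, the two new centres being erased in step 6 and reset in steps 7 and 8.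

**Step 6**
Reactants: 9 C1–C2 aldol adduct
Product: 10 2-acyl enone (β-diketone drawn as its ring-enol tautomer)
Conditions: IBX, EtOAc, 77 °C
Reagents that add atoms: none
Why: IBX oxidation of a β-hydroxy ketone stops cleanly at the enolised β-diketone, merges all aldol diastereomers into one compound and spares both alkenes and the acetonide.

**Step 7**
Reactants: 10 2-acyl enone
Product: 11 C1-methylated β-diketone (C1 methyl β and acyl chain α)
Conditions: K2CO3, MeI, acetone, rt → 40 °C
Reagents that add atoms: iodomethane CI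
Why: C-alkylation of the stabilised β-diketone enolate by the soft electrophile MeI, in which A(1,2) strain against the acyl group pushes the neighbouring isopropenyl group pseudoaxial, so that methyl enters from the opposite β face and sets quaternary C1.

**Step 8**
Reactants: 11 C1-methylated β-diketone
Product: 12 (2S)-β-hydroxy enone
Conditions: (R)-2-methyl-CBS-oxazaborolidine (0.5 equiv), catecholborane (1.5 equiv), toluene, −78 → −40 °C; MeOH, H2O
Reagents that add atoms: none
Why: Corey–Bakshi–Shibata reduction, in which the C2 ketone offers a clear large (quaternary C1) versus small (CH2) pair, so the (R)-catalyst gives the (2S)-alcohol, whereas the conjugated C10 ketone, flanked by two large groups, reacts far more slowly and catecholborane does not hydroborate the alkenes.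

**Step 9**
Reactants: 12 (2S)-β-hydroxy enone
Product: 13 C2 isovalerate enone
Conditions: isovaleryl chloride, pyridine, DMAP (cat.), CH2Cl2, 0 °C → rt
Reagents that add atoms: isovaleryl chloride CC(C)CC(Cl)=O
Why: DMAP-catalysed acylation installs the final C2 ester with retention at C2 and at the same time blocks retro-aldol cleavage of the C1–C2 bond in all later basic steps.

**Step 10**
Reactants: 13 C2 isovalerate enone
Product: 14 11β,12β-epoxy ketone
Conditions: t-BuOOH, BnNMe3OH (cat.), THF, 0 °C
Reagents that add atoms: tert-butyl hydroperoxide CC(C)(C)OO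
Why: Weitz–Scheffer nucleophilic epoxidation, in which the bulky peroxide anion adds axially to C12 trans to the C14 isopropenyl group as in carvone itself, setting the β-epoxide (C11 and C12) without touching the electron-rich isopropenyl alkene or the hindered ester.

**Step 11**
Reactants: 14 11β,12β-epoxy ketone
Product: 16 C14α acetyl epoxy ketone, via secondary ozonide 15 (not isolated)
Conditions: O3, CH2Cl2, −78 °C; Me2S, −78 °C → rt
Reagents that add atoms: ozone [O-][O+]=O
Why: Ozonolysis at the one stage where the isopropenyl group is the only alkene in the molecule, with a neutral work-up that does not epimerise C14.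

**Step 12**
Reactants: 16 C14α acetyl epoxy ketone
Product: 17 C14α acetate epoxy ketone
Conditions: mCPBA, CH2Cl2, rt
Reagents that add atoms: 3-chloroperoxybenzoic acid OOC(=O)c1cccc(Cl)c1
Why: Baeyer–Villiger oxidation, in which secondary C14 migrates in preference to methyl with retention, so the acetyl group becomes the final (14S)-acetate, while the doubly flanked C10 epoxy ketone is too hindered to add peracid and no alkene is left to epoxidise.

**Step 13**
Reactants: 17 C14α acetate epoxy ketone
Product: 18 C10 carbinol (epimer mixture at C10)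
Conditions: NaBH4, MeOH–CH2Cl2, −20 °C
Reagents that add atoms: none
Why: Borohydride reduction, in which the small hydride still reaches the epoxide-activated ketone while esters, epoxide and acetonide are inert at this temperature, and the new C10 centre is destroyed again in step 15.

**Step 14**
Reactants: 18 C10 carbinol
Product: 19 C10 O-phenyl thionocarbonate
Conditions: PhOC(S)Cl, DMAP, MeCN, 50 °C
Reagents that add atoms: O-phenyl chlorothionoformate ClC(=S)Oc1ccccc1
Why: Thioacyl transfer through the DMAP thioacylpyridinium salt (the thionocarbonate used for Barton–McCombie chemistry) derivatises the hindered hydroxyl without forming an alkoxide, which avoids Payne rearrangement and acyl migration from C2 or C14.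

**Step 15**
Reactants: 19 C10 O-phenyl thionocarbonate
Product: 20 C12β allylic alcohol (C10=C11)
Conditions: Bu3SnH, AIBN (cat.), toluene, 100 °C
Reagents that add atoms: none
Why: Barton–McCombie-type generation of the C10 radical is followed by very fast scission of the adjacent C11–O epoxide bond (the radical counterpart of the Wharton transposition), and the alkoxyl radical takes hydrogen from Bu3SnH, so the β C12–O bond is kept while the alkene appears at C10=C11.

**Step 16**
Reactants: 20 C12β allylic alcohol
Product: 23 C8 methyl ketone (acetonyl group on C10β; C11=C12), via mixed ketal 21 (not isolated), via allyl isopropenyl ether 22 (not isolated)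
Conditions: 2-methoxypropene (20 equiv), PPTS (5 mol %), toluene, sealed tube, 125 °C
Reagents that add atoms: 2-methoxypropene COC(C)=C
Why: Ketal Claisen rearrangement of the Saucy–Marbet type, whose [3,3] shift is suprafacial, so the β C12–O bond is traded for the β C10–C9 bond (10S) beside the quaternary carbon and the alkene lands at C11=C12, the acetonide being safe in excess enol ether.

**Step 17**
Reactants: 23 C8 methyl ketone
Product: 25 C7 bromomethyl ketone, via boron enolate 24 (not isolated)
Conditions: n-Bu2BOTf, iPr2NEt, CH2Cl2, −78 °C; NBS, −78 → −20 °C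
Reagents that add atoms: N-bromosuccinimide O=C1CCC(=O)N1Br
Why: Soft enolisation removes a proton from the less hindered methyl group of the only ketone and leaves both esters alone, and the enol borinate is brominated by NBS faster than the trisubstituted alkene (regiospecific α-halogenation).

**Step 18**
Reactants: 25 C7 bromomethyl ketone
Product: 27 butenolide acetonide (ring C formed), via phosphonate ester 26 (not isolated)
Conditions: (EtO)2P(O)CH(Me)CO2H, Cs2CO3, MeCN, rt → 45 °C
Reagents that add atoms: 2-(diethoxyphosphoryl)propanoic acid CCOP(=O)(OCC)C(C)C(=O)O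
Why: SN2 displacement of the activated bromide by the caesium carboxylate is followed by an intramolecular Horner–Wadsworth–Emmons olefination of the C8 ketone, and the five-membered ring closure gives the α-methyl butenolide under conditions too mild for the other esters.

**Step 19**
Reactants: 27 butenolide acetonide
Product: 28 C5,C6-diol
Conditions: AcOH–THF–H2O (4:1:1), 45 °C
Reagents that add atoms: none
Why: Mild acid hydrolysis of the acetonide breaks only the ketal C–O bonds, so C5 keeps its configuration and the esters, butenolide and ring alkene survive.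

**Step 20**
Reactants: 28 C5,C6-diol
Product: 29 C5,C6-bis(triethylsilyl) ether
Conditions: TESOTf, 2,6-lutidine, CH2Cl2, −78 → 0 °C
Reagents that add atoms: triethylsilyl trifluoromethanesulfonate CC[Si](CC)(CC)OS(=O)(=O)C(F)(F)F
Why: Silyl triflate silylation covers even the tertiary C5 hydroxyl with a group that is easy to remove at the end, and lutidine is too weak a base to enolise the butenolide lastingly.

**Step 21**
Reactants: 29 C5,C6-bis(triethylsilyl) ether
Product: 31 C6 aldehyde (C5 OTES), via alkoxysulfonium chloride 30 (not isolated)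
Conditions: (COCl)2, DMSO, CH2Cl2, −78 → −40 °C; Et3N, → 0 °C
Reagents that add atoms: none
Why: Swern oxidation applied directly to a primary triethylsilyl ether, in which only the unhindered C6 ether is exchanged onto sulfur and oxidised while the tertiary C5 ether stays, and the product aldehyde has no α-hydrogen to epimerise.

**Step 22**
Reactants: 31 C6 aldehyde
Product: 33 macrocyclic aldol silyl ether (ring B closed; mixture at C6 and C7), via silyloxyfuran 32 (not isolated)
Conditions: TBSOTf (3 equiv), Et3N (5 equiv), CH2Cl2 (1 mM, slow addition of 31), 0 °C → rt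
Reagents that add atoms: tert-butyldimethylsilyl trifluoromethanesulfonate CC(C)(C)[Si](C)(C)OS(=O)(=O)C(F)(F)F
Why: Intramolecular vinylogous Mukaiyama aldol, in which the only acidic protons (C7) give the 2-silyloxyfuran, its free γ-carbon attacks the TBSOTf-activated non-enolisable aldehyde, the trans-diequatorial C2 and C9 arms on ring A hold the termini close, silyl transfer makes the addition irreversible, and both new centres vanish in step 23.

**Step 23**
Reactants: 33 macrocyclic aldol silyl ether
Product: 34 C5 O-triethylsilyl ether of the target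
Conditions: DBU, CH2Cl2, rt
Reagents that add atoms: none
Why: E1cB elimination through the planar furanolate expels the C6 silyloxide from either diastereomer, and the ten-membered ring accepts only the ring-cis alkene with C5 syn to C8, which is the required (6E) geometry.

**Step 24**
Reactants: 34 C5 O-triethylsilyl ether of the target
Product: 35 target CNP0208239.1
Conditions: HF·pyridine, pyridine, THF, 0 °C
Reagents that add atoms: none
Why: Buffered fluoride desilylation cleaves only the Si–O bond, so the acid-sensitive tertiary allylic alcohol keeps its (5S) configuration and both esters and the enol lactone remain intact.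

**Compound list**
1 | methallyl alcohol | C=C(C)CO | starting material
2 | (R)-2-methylglycidol | OC[C@]1(C)CO1 | intermediate
3 | (S)-2-methylhex-5-ene-1,2-diol | C=CCC[C@](C)(O)CO | intermediate
4 | (4S)-4-(but-3-enyl)-2,2,4-trimethyl-1,3-dioxolane | C=CCC[C@@]1(C)COC(C)(C)O1 | intermediate
5 | secondary ozonide of 4 (trioxolane carbon unspecified) | C1OC(CC[C@@]2(C)COC(C)(C)O2)OO1 | intermediate
6 | 3-[(4S)-2,2,4-trimethyl-1,3-dioxolan-4-yl]propanal (C2–C6 aldehyde) | O=CCC[C@@]1(C)COC(C)(C)O1 | intermediate
7 | (S)-(+)-carvone | CC(=C)[C@H]1CC=C(C)C(=O)C1 | starting material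
8 | lithium cross-conjugated dienolate of carvone | [Li+].CC(=C)[C@H]1CC=C(C)C([O-])=C1 | intermediate
9 | aldol adduct, side chain on C1 trans to isopropenyl, C2 carbinol epimers | CC(=C)[C@H]1CC=C(C)C(=O)[C@@H]1C(O)CC[C@@]2(C)COC(C)(C)O2 | intermediate
10 | 2-acyl enone, ring-enol tautomer of the β-diketone | CC(=C)[C@H]1CC=C(C)C(O)=C1C(=O)CC[C@@]2(C)COC(C)(C)O2 | intermediate
11 | C1-methylated β-diketone, methyl β (trans to isopropenyl), acyl chain α | CC(=C)[C@H]1CC=C(C)C(=O)[C@@]1(C)C(=O)CC[C@@]2(C)COC(C)(C)O2 | intermediate
12 | (2S)-β-hydroxy enone | CC(=C)[C@H]1CC=C(C)C(=O)[C@@]1(C)[C@@H](O)CC[C@@]2(C)COC(C)(C)O2 | intermediate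
13 | C2 isovalerate enone | CC(=C)[C@H]1CC=C(C)C(=O)[C@@]1(C)[C@@H](OC(=O)CC(C)C)CC[C@@]2(C)COC(C)(C)O2 | intermediate
14 | 11β,12β-epoxy ketone | CC(=C)[C@H]1C[C@@H]2O[C@]2(C)C(=O)[C@@]1(C)[C@@H](OC(=O)CC(C)C)CC[C@@]3(C)COC(C)(C)O3 | intermediate
15 | secondary ozonide of 14 (trioxolane carbon unspecified) | CC1(OCOO1)[C@H]2C[C@@H]3O[C@]3(C)C(=O)[C@@]2(C)[C@@H](OC(=O)CC(C)C)CC[C@@]4(C)COC(C)(C)O4 | intermediate
16 | C14α acetyl epoxy ketone | CC(=O)[C@H]1C[C@@H]2O[C@]2(C)C(=O)[C@@]1(C)[C@@H](OC(=O)CC(C)C)CC[C@@]3(C)COC(C)(C)O3 | intermediate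
17 | C14α acetate epoxy ketone | CC(=O)O[C@H]1C[C@@H]2O[C@]2(C)C(=O)[C@@]1(C)[C@@H](OC(=O)CC(C)C)CC[C@@]3(C)COC(C)(C)O3 | intermediate
18 | C10 carbinol, both C10 epimers | CC(=O)O[C@H]1C[C@@H]2O[C@]2(C)C(O)[C@@]1(C)[C@@H](OC(=O)CC(C)C)CC[C@@]3(C)COC(C)(C)O3 | intermediate
19 | C10 O-phenyl thionocarbonate, both C10 epimers | CC(=O)O[C@H]1C[C@@H]2O[C@]2(C)C(OC(=S)Oc4ccccc4)[C@@]1(C)[C@@H](OC(=O)CC(C)C)CC[C@@]3(C)COC(C)(C)O3 | intermediate
20 | C12β (12S) allylic alcohol with C10=C11 | CC(=O)O[C@H]1C[C@H](O)C(C)=C[C@@]1(C)[C@@H](OC(=O)CC(C)C)CC[C@@]2(C)COC(C)(C)O2 | intermediate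
21 | C12 2-methoxyprop-2-yl ether (mixed ketal) | CC(=O)O[C@H]1C[C@H](OC(C)(C)OC)C(C)=C[C@@]1(C)[C@@H](OC(=O)CC(C)C)CC[C@@]2(C)COC(C)(C)O2 | intermediate
22 | C12 isopropenyl ether | CC(=O)O[C@H]1C[C@H](OC(C)=C)C(C)=C[C@@]1(C)[C@@H](OC(=O)CC(C)C)CC[C@@]2(C)COC(C)(C)O2 | intermediate
23 | C8 methyl ketone, acetonyl on C10β, C11=C12 | CC(=O)O[C@H]1CC=C(C)[C@H](CC(C)=O)[C@@]1(C)[C@@H](OC(=O)CC(C)C)CC[C@@]2(C)COC(C)(C)O2 | intermediate
24 | dibutylboron enolate (C7=C8) | CC(=O)O[C@H]1CC=C(C)[C@H](CC(=C)OB(CCCC)CCCC)[C@@]1(C)[C@@H](OC(=O)CC(C)C)CC[C@@]2(C)COC(C)(C)O2 | intermediate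
25 | C7 bromomethyl ketone | CC(=O)O[C@H]1CC=C(C)[C@H](CC(=O)CBr)[C@@]1(C)[C@@H](OC(=O)CC(C)C)CC[C@@]2(C)COC(C)(C)O2 | intermediate
26 | C7 2-(diethoxyphosphoryl)propanoate (phosphonate carbon unspecified) | CC(=O)O[C@H]1CC=C(C)[C@H](CC(=O)COC(=O)C(C)P(=O)(OCC)OCC)[C@@]1(C)[C@@H](OC(=O)CC(C)C)CC[C@@]2(C)COC(C)(C)O2 | intermediate
27 | butenolide acetonide | CC(=O)O[C@H]1CC=C(C)[C@H](CC2=C(C)C(=O)OC2)[C@@]1(C)[C@@H](OC(=O)CC(C)C)CC[C@@]3(C)COC(C)(C)O3 | intermediate
28 | C5,C6-diol | CC(=O)O[C@H]1CC=C(C)[C@H](CC2=C(C)C(=O)OC2)[C@@]1(C)[C@@H](OC(=O)CC(C)C)CC[C@](C)(O)CO | intermediate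
29 | C5,C6-bis(triethylsilyl) ether | CC(=O)O[C@H]1CC=C(C)[C@H](CC2=C(C)C(=O)OC2)[C@@]1(C)[C@@H](OC(=O)CC(C)C)CC[C@](C)(O[Si](CC)(CC)CC)CO[Si](CC)(CC)CC | intermediate
30 | C6 alkoxydimethylsulfonium chloride | CC(=O)O[C@H]1CC=C(C)[C@H](CC2=C(C)C(=O)OC2)[C@@]1(C)[C@@H](OC(=O)CC(C)C)CC[C@](C)(O[Si](CC)(CC)CC)CO[S+](C)C.[Cl-] | intermediate
31 | C6 aldehyde, C5 OTES | CC(=O)O[C@H]1CC=C(C)[C@H](CC2=C(C)C(=O)OC2)[C@@]1(C)[C@@H](OC(=O)CC(C)C)CC[C@](C)(O[Si](CC)(CC)CC)C=O | intermediate
32 | 2-(tert-butyldimethylsilyloxy)furan aldehyde | CC(=O)O[C@H]1CC=C(C)[C@H](Cc2coc(O[Si](C)(C)C(C)(C)C)c2C)[C@@]1(C)[C@@H](OC(=O)CC(C)C)CC[C@](C)(O[Si](CC)(CC)CC)C=O | intermediate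
33 | macrocyclic aldol, C6 OTBS, C5 OTES, mixture at C6 and C7 | CC(=O)O[C@H]1CC=C(C)[C@@H]2CC3=C(C)C(=O)OC3C(O[Si](C)(C)C(C)(C)C)[C@@](C)(O[Si](CC)(CC)CC)CC[C@H](OC(=O)CC(C)C)[C@@]12C | intermediate
34 | C5 O-triethylsilyl ether of the target, (6E) | CC(=O)O[C@H]1CC=C(C)[C@@H]2CC3=C(C)C(=O)O/C3=C/[C@@](C)(O[Si](CC)(CC)CC)CC[C@H](OC(=O)CC(C)C)[C@@]12C | intermediate
35 | CNP0208239.1, (1S,2S,5S,6E,10S,14S) briarane with C14 acetate, C2 isovalerate and C5 hydroxyl | CC(=O)O[C@H]1CC=C(C)[C@@H]2CC3=C(C)C(=O)O/C3=C/[C@@](C)(O)CC[C@H](OC(=O)CC(C)C)[C@@]12C | target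

**Total step count:** 24 (steps 1–4 make aldehyde 6; steps 5–24 run from carvone).
**Longest linear sequence:** 24 steps (1 → 35); 20 steps counted from 7.

**Three steps most likely to fail**

Step 22 (closure of the ten-membered ring) is the most likely to fail. The hindered aldehyde may simply sit beside the silyloxyfuran, or it may oligomerise. The fallback sets out from 31 and replaces the reversible addition by an olefination. The silyloxyfuran 32, which forms in any case, is intercepted at −78 °C with N-bromosuccinimide to give the γ-bromobutenolide aldehyde F1. PPh3 in MeCN converts this into the butenolide triphenylphosphonium bromide F2. Slow addition of F2 to Et3N in CH2Cl2 at high dilution then closes ring B by an intramolecular Wittig reaction of the stabilised ylide. This route comes back at 34 and so replaces steps 22 and 23 together.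

Step 14 (thioacylation of the C10 hydroxyl) is the second risk. The hydroxyl lies between two fully substituted carbons, so acylation may stall or may let the neighbouring esters migrate. The fallback sets out from 17 and never makes the alcohol. Hydrazine hydrate buffered with AcOH in MeOH (0 °C → rt) condenses with the activated ketone to the α,β-epoxy hydrazone F3. F3 collapses in the classical Wharton transposition with loss of nitrogen, keeping the β C12–O bond. This route comes back at 20 and replaces steps 13 to 15.

Step 8 (reduction of C2 in the presence of the C10 enone) is the third risk, because the two carbonyl groups may not be told apart. The fallback sets out from 11 and gives up on chemoselectivity in the reduction. Excess catecholborane with the same (R)-oxazaborolidine reduces both carbonyls, C2 still under catalyst control, to the C2,C10-diol F4. MnO2 in CH2Cl2 then oxidises only the allylic C10 carbinol back to the enone. This route comes back at 12.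

**Further compounds**
F1 | step 22 | γ-bromobutenolide aldehyde (C7 unspecified) | CC(=O)O[C@H]1CC=C(C)[C@H](CC2=C(C)C(=O)OC2Br)[C@@]1(C)[C@@H](OC(=O)CC(C)C)CC[C@](C)(O[Si](CC)(CC)CC)C=O
F2 | step 22 | butenolide triphenylphosphonium bromide (C7 unspecified) | CC(=O)O[C@H]1CC=C(C)[C@H](CC2=C(C)C(=O)OC2[P+](c3ccccc3)(c4ccccc4)c5ccccc5)[C@@]1(C)[C@@H](OC(=O)CC(C)C)CC[C@](C)(O[Si](CC)(CC)CC)C=O.[Br-]
F3 | step 14 | α,β-epoxy hydrazone of 17 | CC(=O)O[C@H]1C[C@@H]2O[C@]2(C)C(=NN)[C@@]1(C)[C@@H](OC(=O)CC(C)C)CC[C@@]3(C)COC(C)(C)O3
F4 | step 8 | C2,C10-diol, (2S), C10 epimers | CC(=C)[C@H]1CC=C(C)C(O)[C@@]1(C)[C@@H](O)CC[C@@]2(C)COC(C)(C)O2
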